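**Retrosynthetic overview**

1. The route rests on the carbocycle: C6 (H, aryl) and the quaternary C1 (CH3 trans to aryl) are adjacent, lie β and α to the one-carbon arm on C1 (carboxyl level, later the styryl CH), and C6 is allylic to the C4=C5 alkene. The ring is therefore the 1,4-adduct of a 4-methylcyclohexa-1,3-diene-1-carboxyl derivative.
2. Key disconnection: the C6–aryl and C1–CH3 bonds, both made in one flask by adding aryllithium 10 to the (4R)-tert-butyl dienyl oxazoline 6 and trapping the azaenolate with iodomethane; no ring is closed in this step.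
3. The C1 arm is then taken from oxazoline to aldehyde to (E)-iodoalkene and joined by Suzuki coupling to the preformed 7-methoxycoumarin-8-yl boronate 20.
4. The second coumarin is built last on the C6 aryl group: MOM removal, ortho-formylation, ylide-based lactone annulation.
5. Ring order: carbocycle (bought as enone 1), oxazoline (step 3, auxiliary, cleaved in step 6), first coumarin (bought as umbelliferone 17), second pyranone ring (step 14).

Key step: step 5

Remark on locants: the carbocycle is numbered C1 (quaternary), C2, C3, C4 (methyl-bearing, C4=C5), C6 (aryl-bearing) in the text and in all names; the descriptors at C1 and C6 change along the route only because the priority of the C1 arm changes, while the geometry (aryl cis to the C1 arm, methyl trans to aryl) stays the same.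

Assumption: the nitrogen-bound aryllithium is delivered to the diene face opposite the tert-butyl group, as is usual for 4-tert-butyl oxazolines; on this basis (R)-tert-leucinol is the enantiomer that leads to the target, and its mirror image would be used if the sense proved opposite.

**Route**

Step 1
Reactants: 1 4-methylcyclohex-2-en-1-one (racemic)
Product: 2 4-methylcyclohexa-1,3-dien-1-yl trifluoromethanesulfonate
Conditions: Tf2O, 2,6-di-tert-butyl-4-methylpyridine, CH2Cl2, 0 °C → rt
Reagents that add atoms: triflic anhydride, O=S(=O)(OS(=O)(=O)C(F)(F)F)C(F)(F)F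
Why: Enol triflate formation from an enone: O-triflation gives an allyl cation that should lose the γ-proton at C4 to the hindered pyridine, giving the linearly conjugated, more substituted 1-triflyloxy-1,3-diene and erasing the stereocentre of 1.

Step 2
Reactants: 2 4-methylcyclohexa-1,3-dien-1-yl trifluoromethanesulfonate; 3 (R)-tert-leucinol
Product: 4 N-[(2R)-1-hydroxy-3,3-dimethylbutan-2-yl]-4-methylcyclohexa-1,3-diene-1-carboxamide
Conditions: Pd(OAc)2, PPh3, Et3N, CO (1 atm), DMF, 40 °C
Reagents that add atoms: carbon monoxide, [C-]#[O+]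
Why: Palladium-catalysed aminocarbonylation of an alkenyl triflate: oxidative addition, CO insertion and capture of the acylpalladium by the amine of 3 (nitrogen before oxygen) should give the hydroxy amide with the diene and the auxiliary stereocentre untouched.

Step 3
Reactants: 4 N-[(2R)-1-hydroxy-3,3-dimethylbutan-2-yl]-4-methylcyclohexa-1,3-diene-1-carboxamide
Product: 6 (4R)-4-tert-butyl-2-(4-methylcyclohexa-1,3-dien-1-yl)-4,5-dihydro-1,3-oxazole, via mesylate 5 (not isolated)
Conditions: MsCl, Et3N, CH2Cl2, 0 °C, then reflux; handled under argon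
Reagents that add atoms: none
Why: Cyclodehydration of a β-hydroxy amide: the primary mesylate is displaced by the amide oxygen (5-exo-tet) to close the oxazoline, and the stereocentre is not involved and stays (R).

Step 4
Reactants: 7 3-methoxyphenol
Product: 8 1-methoxy-3-(methoxymethoxy)benzene
Conditions: MOMCl, iPr2NEt, CH2Cl2, 0 °C → rt
Reagents that add atoms: chloromethyl methyl ether, COCCl
Why: Williamson-type O-alkylation of the phenol installs the acetal that later directs the lithiation to C2 and tolerates organolithium reagents.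

Step 5
Reactants: 8 1-methoxy-3-(methoxymethoxy)benzene; 6 (4R)-4-tert-butyl-2-(4-methylcyclohexa-1,3-dien-1-yl)-4,5-dihydro-1,3-oxazole; 9 iodomethane
Product: 12 (4R)-4-tert-butyl-2-[(1S,6S)-6-[2-methoxy-6-(methoxymethoxy)phenyl]-1,4-dimethylcyclohex-4-en-1-yl]-4,5-dihydro-1,3-oxazole, via aryllithium 10 (not isolated), via lithium azaenolate 11 (not isolated)
Conditions: 8 (slight excess over base), n-BuLi, THF, 0 °C; then 6, −78 → −30 °C; then MeI, −78 °C → rt
Reagents that add atoms: iodomethane (compound 9), CI
Why: The aryllithium, made by ortho-lithiation between the two oxygen substituents, binds the oxazoline nitrogen and transfers its aryl group to the β-carbon C6 through a six-membered Li–N=C–C1=C6 array, and the resulting lithium azaenolate is C-methylated at C1; the closest known reaction type is the chiral-oxazoline-directed tandem organolithium conjugate addition and electrophile trapping of 1-naphthyl and alkenyl oxazolines, which accepts aryllithiums. No ring is closed. C6 is set by the auxiliary: in the reactive s-cis conformer (N syn to C6) the tert-butyl group of the (4R)-oxazoline covers the face that would lead to the mirror-image ring, so the aryl group should enter from the other face and give the (6S) centre of 12 (6R in the target after the priority change). C1 is set by the new C6 substituent: the planar azaenolate should be methylated anti to the bulky di-ortho-substituted aryl group, which places methyl trans to aryl and the oxazoline cis to it. 1,4- over 1,6-addition is secured by nitrogen-directed delivery to the nearer β-carbon and by the methyl group on C4, where 1,6-attack would have to create a quaternary carbon. Deprotonation at C3 or at the C4 methyl group is the competing process and is held back by low temperature and by using the aryllithium free of residual butyllithium.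

Step 6
Reactants: 12 (4R)-4-tert-butyl-2-[(1S,6S)-6-[2-methoxy-6-(methoxymethoxy)phenyl]-1,4-dimethylcyclohex-4-en-1-yl]-4,5-dihydro-1,3-oxazole
Product: 15 (1S,6S)-6-[2-methoxy-6-(methoxymethoxy)phenyl]-1,4-dimethylcyclohex-4-ene-1-carbaldehyde, via N-methyloxazolinium triflate 13 (not isolated), via N-methyloxazolidine 14 (not isolated)
Conditions: MeOTf, CH2Cl2, rt; NaBH4, THF/MeOH, 0 °C; oxalic acid, THF/H2O, rt
Reagents that add atoms: water, O
Why: Standard unmasking of a 2-substituted oxazoline as an aldehyde: N-methylation activates C2, hydride adds once to give the N,O-aminal 14, and mild aqueous acid hydrolyses it without cleaving the aryl MOM ether; the aldehyde is α-quaternary and cannot epimerise.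

Step 7
Reactants: 15 (1S,6S)-6-[2-methoxy-6-(methoxymethoxy)phenyl]-1,4-dimethylcyclohex-4-ene-1-carbaldehyde
Product: 16 (1S,6R)-1-[(E)-2-iodoethenyl]-6-[2-methoxy-6-(methoxymethoxy)phenyl]-1,4-dimethylcyclohex-4-ene
Conditions: CrCl2, CHI3, THF, 0 °C → rt
Reagents that add atoms: iodoform, IC(I)I
Why: Takai olefination: the geminal dichromium species from CHI3 and CrCl2 adds to the aldehyde and eliminates to the (E)-iodoalkene under near-neutral conditions that the MOM ether and the ring alkene should tolerate.

Step 8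
Reactants: 17 umbelliferone (7-hydroxy-2H-chromen-2-one)
Product: 18 7-hydroxy-8-iodo-2H-chromen-2-one
Conditions: I2, KI, aq. NH3, rt
Reagents that add atoms: iodine, II
Why: Electrophilic aromatic iodination of the phenoxide; C8, between the two ring oxygens, is the most activated position of 7-hydroxycoumarin and should be iodinated selectively.

Step 9
Reactants: 18 7-hydroxy-8-iodo-2H-chromen-2-one; 9 iodomethane
Product: 19 8-iodo-7-methoxy-2H-chromen-2-one
Conditions: MeI, K2CO3, acetone, reflux
Reagents that add atoms: iodomethane (compound 9), CI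
Why: Williamson O-methylation of the phenol; the lactone is stable to carbonate in acetone.

Step 10
Reactants: 19 8-iodo-7-methoxy-2H-chromen-2-one
Product: 20 7-methoxy-8-(4,4,5,5-tetramethyl-1,3,2-dioxaborolan-2-yl)-2H-chromen-2-one
Conditions: B2pin2, PdCl2(dppf), KOAc, 1,4-dioxane, 85 °C
Reagents that add atoms: bis(pinacolato)diboron, CC1(C)OB(OC1(C)C)B1OC(C)(C)C(C)(C)O1
Why: Miyaura borylation: oxidative addition of the aryl iodide, acetate-assisted transmetalation and reductive elimination should give the pinacol boronate, which resists protodeboronation better than the free di-ortho-oxygenated boronic acid.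

Step 11
Reactants: 16 (1S,6R)-1-[(E)-2-iodoethenyl]-6-[2-methoxy-6-(methoxymethoxy)phenyl]-1,4-dimethylcyclohex-4-ene; 20 7-methoxy-8-(4,4,5,5-tetramethyl-1,3,2-dioxaborolan-2-yl)-2H-chromen-2-one
Product: 21 7-methoxy-8-[(E)-2-[(1R,6R)-6-[2-methoxy-6-(methoxymethoxy)phenyl]-1,4-dimethylcyclohex-4-en-1-yl]ethenyl]-2H-chromen-2-one
Conditions: Pd(OAc)2, SPhos, K3PO4, THF/H2O, 60 °C
Reagents that add atoms: none
Why: Suzuki–Miyaura coupling: the alkenyl iodide adds to zerovalent palladium with retention of the (E) geometry, the bulky biarylphosphine promotes transmetalation of the hindered boronate, and phosphate is a mild enough base for the lactone.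

Step 12
Reactants: 21 7-methoxy-8-[(E)-2-[(1R,6R)-6-[2-methoxy-6-(methoxymethoxy)phenyl]-1,4-dimethylcyclohex-4-en-1-yl]ethenyl]-2H-chromen-2-one
Product: 23 8-[(E)-2-[(1R,6R)-6-(2-hydroxy-6-methoxyphenyl)-1,4-dimethylcyclohex-4-en-1-yl]ethenyl]-7-methoxy-2H-chromen-2-one, via aryl trimethylsilyl ether 22 (not isolated)
Conditions: TMSOTf, 2,2'-bipyridyl, MeCN, 0 °C → rt; then H2O
Reagents that add atoms: none
Why: Non-protic cleavage of an aryl MOM ether: TMSOTf with 2,2'-bipyridyl converts the acetal into the aryl silyl ether, which water hydrolyses, and the absence of free Brønsted acid should keep the phenol from adding to the C4=C5 alkene.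

Step 13
Reactants: 23 8-[(E)-2-[(1R,6R)-6-(2-hydroxy-6-methoxyphenyl)-1,4-dimethylcyclohex-4-en-1-yl]ethenyl]-7-methoxy-2H-chromen-2-one
Product: 25 8-[(E)-2-[(1R,6R)-6-(3-formyl-2-hydroxy-6-methoxyphenyl)-1,4-dimethylcyclohex-4-en-1-yl]ethenyl]-7-methoxy-2H-chromen-2-one, via hydroxymethylphenol 24 (not isolated)
Conditions: MgCl2, Et3N, (CH2O)n, MeCN, reflux
Reagents that add atoms: paraformaldehyde (as formaldehyde), C=O
Why: Magnesium-mediated ortho-formylation of a phenol (Casnati–Skattebøl): the magnesium phenoxide directs formaldehyde to the only free ortho position, which is para to the methoxy group, and a second formaldehyde oxidises the benzylic alkoxide to the salicylaldehyde.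

Step 14
Reactants: 25 8-[(E)-2-[(1R,6R)-6-(3-formyl-2-hydroxy-6-methoxyphenyl)-1,4-dimethylcyclohex-4-en-1-yl]ethenyl]-7-methoxy-2H-chromen-2-one
Product: 27 8-[(E)-2-[(1R,6R)-6-(7-methoxy-2-oxo-2H-chromen-8-yl)-1,4-dimethylcyclohex-4-en-1-yl]ethenyl]-7-methoxy-2H-chromen-2-one (CNP0156435.1), via aryl phosphoranylideneacetate 26 (not isolated)
Conditions: Ph3P=C=C=O, toluene, 100 °C
Reagents that add atoms: (triphenylphosphoranylidene)ketene, O=C=C=P(c1ccccc1)(c1ccccc1)c1ccccc1
Why: Bestmann ylide annulation: the phenol adds to the ketenylidene ylide to give an ester-stabilised ylide that undergoes intramolecular Wittig olefination with the ortho formyl group, closing the pyranone with its cis C3=C4 bond directly, at a temperature well below that at which the 1,5-diene (styryl C=C, C1, C6, C5=C4) could undergo a [3,3] shift.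

**Compound list**

1 | 4-methylcyclohex-2-en-1-one (racemic) | CC1CCC(=O)C=C1 | starting material
2 | 4-methylcyclohexa-1,3-dien-1-yl trifluoromethanesulfonate | CC1=CC=C(OS(=O)(=O)C(F)(F)F)CC1 | intermediate
3 | (R)-tert-leucinol, (2R)-2-amino-3,3-dimethylbutan-1-ol | CC(C)(C)[C@@H](N)CO | starting material
4 | N-[(2R)-1-hydroxy-3,3-dimethylbutan-2-yl]-4-methylcyclohexa-1,3-diene-1-carboxamide | CC1=CC=C(CC1)C(=O)N[C@@H](CO)C(C)(C)C | intermediate
5 | (2R)-3,3-dimethyl-2-[(4-methylcyclohexa-1,3-diene-1-carbonyl)amino]butyl methanesulfonate | CC1=CC=C(CC1)C(=O)N[C@@H](COS(C)(=O)=O)C(C)(C)C | intermediate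
6 | (4R)-4-tert-butyl-2-(4-methylcyclohexa-1,3-dien-1-yl)-4,5-dihydro-1,3-oxazole | CC(C)(C)[C@@H]1COC(=N1)C1=CC=C(C)CC1 | intermediate
7 | 3-methoxyphenol | COc1cccc(O)c1 | starting material
8 | 1-methoxy-3-(methoxymethoxy)benzene | COCOc1cccc(OC)c1 | intermediate
9 | iodomethane | CI | starting material
10 | 2-lithio-1-methoxy-3-(methoxymethoxy)benzene | [Li]c1c(OC)cccc1OCOC | intermediate
11 | lithium azaenolate from 6 and 10: N-lithio (4R)-4-tert-butyl-2-[(6S)-6-[2-methoxy-6-(methoxymethoxy)phenyl]-4-methylcyclohex-4-en-1-ylidene]-1,3-oxazolidine | CC(C)(C)[C@@H]1COC(N1[Li])=C1CCC(C)=C[C@H]1c1c(OC)cccc1OCOC | intermediate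
12 | (4R)-4-tert-butyl-2-[(1S,6S)-6-[2-methoxy-6-(methoxymethoxy)phenyl]-1,4-dimethylcyclohex-4-en-1-yl]-4,5-dihydro-1,3-oxazole | CC(C)(C)[C@@H]1COC(=N1)[C@@]1(C)CCC(C)=C[C@H]1c1c(OC)cccc1OCOC | intermediate
13 | (4R)-4-tert-butyl-2-[(1S,6S)-6-[2-methoxy-6-(methoxymethoxy)phenyl]-1,4-dimethylcyclohex-4-en-1-yl]-3-methyl-4,5-dihydro-1,3-oxazol-3-ium trifluoromethanesulfonate | CC(C)(C)[C@@H]1COC(=[N+]1C)[C@@]1(C)CCC(C)=C[C@H]1c1c(OC)cccc1OCOC.[O-]S(=O)(=O)C(F)(F)F | intermediate
14 | (4R)-4-tert-butyl-2-[(1S,6S)-6-[2-methoxy-6-(methoxymethoxy)phenyl]-1,4-dimethylcyclohex-4-en-1-yl]-3-methyl-1,3-oxazolidine (epimers at oxazolidine C2) | CC(C)(C)[C@@H]1COC(N1C)[C@@]1(C)CCC(C)=C[C@H]1c1c(OC)cccc1OCOC | intermediate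
15 | (1S,6S)-6-[2-methoxy-6-(methoxymethoxy)phenyl]-1,4-dimethylcyclohex-4-ene-1-carbaldehyde | O=C[C@@]1(C)CCC(C)=C[C@H]1c1c(OC)cccc1OCOC | intermediate
16 | (1S,6R)-1-[(E)-2-iodoethenyl]-6-[2-methoxy-6-(methoxymethoxy)phenyl]-1,4-dimethylcyclohex-4-ene | I/C=C/[C@@]1(C)CCC(C)=C[C@H]1c1c(OC)cccc1OCOC | intermediate
17 | umbelliferone, 7-hydroxy-2H-chromen-2-one | Oc1ccc2ccc(=O)oc2c1 | starting material
18 | 7-hydroxy-8-iodo-2H-chromen-2-one | Oc1ccc2ccc(=O)oc2c1I | intermediate
19 | 8-iodo-7-methoxy-2H-chromen-2-one | COc1ccc2ccc(=O)oc2c1I | intermediate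
20 | 7-methoxy-8-(4,4,5,5-tetramethyl-1,3,2-dioxaborolan-2-yl)-2H-chromen-2-one | COc1ccc2ccc(=O)oc2c1B1OC(C)(C)C(C)(C)O1 | intermediate
21 | 7-methoxy-8-[(E)-2-[(1R,6R)-6-[2-methoxy-6-(methoxymethoxy)phenyl]-1,4-dimethylcyclohex-4-en-1-yl]ethenyl]-2H-chromen-2-one | COc1ccc2ccc(=O)oc2c1/C=C/[C@@]1(C)CCC(C)=C[C@H]1c1c(OC)cccc1OCOC | intermediate
22 | 7-methoxy-8-[(E)-2-[(1R,6R)-6-[2-methoxy-6-(trimethylsilyloxy)phenyl]-1,4-dimethylcyclohex-4-en-1-yl]ethenyl]-2H-chromen-2-one | COc1ccc2ccc(=O)oc2c1/C=C/[C@@]1(C)CCC(C)=C[C@H]1c1c(OC)cccc1O[Si](C)(C)C | intermediate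
23 | 8-[(E)-2-[(1R,6R)-6-(2-hydroxy-6-methoxyphenyl)-1,4-dimethylcyclohex-4-en-1-yl]ethenyl]-7-methoxy-2H-chromen-2-one | COc1ccc2ccc(=O)oc2c1/C=C/[C@@]1(C)CCC(C)=C[C@H]1c1c(OC)cccc1O | intermediate
24 | 8-[(E)-2-[(1R,6R)-6-[2-hydroxy-3-(hydroxymethyl)-6-methoxyphenyl]-1,4-dimethylcyclohex-4-en-1-yl]ethenyl]-7-methoxy-2H-chromen-2-one (present as its magnesium salt) | COc1ccc2ccc(=O)oc2c1/C=C/[C@@]1(C)CCC(C)=C[C@H]1c1c(OC)ccc(CO)c1O | intermediate
25 | 8-[(E)-2-[(1R,6R)-6-(3-formyl-2-hydroxy-6-methoxyphenyl)-1,4-dimethylcyclohex-4-en-1-yl]ethenyl]-7-methoxy-2H-chromen-2-one | COc1ccc2ccc(=O)oc2c1/C=C/[C@@]1(C)CCC(C)=C[C@H]1c1c(OC)ccc(C=O)c1O | intermediate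
26 | 6-formyl-3-methoxy-2-[(1R,6R)-6-[(E)-2-(7-methoxy-2-oxo-2H-chromen-8-yl)ethenyl]-3,6-dimethylcyclohex-2-en-1-yl]phenyl (triphenylphosphoranylidene)acetate | COc1ccc2ccc(=O)oc2c1/C=C/[C@@]1(C)CCC(C)=C[C@H]1c1c(OC)ccc(C=O)c1OC(=O)C=P(c1ccccc1)(c1ccccc1)c1ccccc1 | intermediate
27 | 8-[(E)-2-[(1R,6R)-6-(7-methoxy-2-oxo-2H-chromen-8-yl)-1,4-dimethylcyclohex-4-en-1-yl]ethenyl]-7-methoxy-2H-chromen-2-one (CNP0156435.1) | COc1ccc2ccc(=O)oc2c1/C=C/[C@@]1(C)CCC(C)=C[C@H]1c1c(OC)ccc2ccc(=O)oc12 | target

**Step count and risks**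

Total step count: 14. Longest linear sequence: 10 steps (steps 1, 2, 3, 5, 6, 7, 11, 12, 13, 14).

Steps most likely to fail:

Step 5. The hindered, internally chelated aryllithium may act as a base instead of a nucleophile (deprotonation at C3 or at the C4 methyl group, followed by aromatisation to the p-tolyl oxazoline), may add too slowly, or may add with poor facial selectivity. The fallback sets out from 8 and comes back at aldehyde 15, replacing the conjugate addition by a cycloaddition. Ortho-lithiation of 8 (n-BuLi, THF, 0 °C) and quenching with DMF should give 2-methoxy-6-(methoxymethoxy)benzaldehyde F1. Claisen–Schmidt condensation with acetone (aq. NaOH) should give (E)-4-[2-methoxy-6-(methoxymethoxy)phenyl]but-3-en-2-one F2, and Wittig methylenation (Ph3P=CH2, THF) should give (E)-1-[2-methoxy-6-(methoxymethoxy)phenyl]-3-methylbuta-1,3-diene F3. A catalytic enantioselective Diels–Alder reaction of F3 with methacrolein (chiral cationic oxazaborolidine from α,α-diphenylprolinol, activated with HNTf2, CH2Cl2, −78 °C) should then give 15 directly. The 1-aryl and 3-methyl groups of the diene both direct the aryl-bearing terminus to the α-carbon of methacrolein, the formyl-endo transition state places aryl and CHO cis, and the catalyst enantiomer is chosen for the (1S,6S) product. Steps 1–3 and 5–6 are then not needed.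

Step 11. The di-ortho-oxygenated boronate may protodeboronate or transmetalate too slowly at the hindered centre, and the aqueous base may open the lactone. The fallback sets out from 15 and 19 and comes back at 21, replacing the cross-coupling of two functionalised partners by a Mizoroki–Heck arylation. Wittig methylenation of 15 (Ph3P=CH2, THF, 0 °C → rt) should give (1R,6R)-1-ethenyl-6-[2-methoxy-6-(methoxymethoxy)phenyl]-1,4-dimethylcyclohex-4-ene F4. Heck reaction of F4 with 19 (Pd(OAc)2, P(o-tol)3, Et3N, DMF, 90 °C) should give 21; because C1 is quaternary, β-hydride elimination can only lead to the (E)-styrene. Steps 7 and 10 are then not needed.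

Step 7. Addition of the dichromium reagent to the neopentyl aldehyde, which is also flanked by the di-ortho-substituted aryl group, may be slow and incomplete, with competing reduction of the aldehyde. The fallback sets out from 15 and comes back at 16, going through an alkyne. Ohira–Bestmann homologation (dimethyl (1-diazo-2-oxopropyl)phosphonate, K2CO3, MeOH, rt; the aldehyde is not enolisable) should give (1S,6R)-1-ethynyl-6-[2-methoxy-6-(methoxymethoxy)phenyl]-1,4-dimethylcyclohex-4-ene F5. Hydrozirconation with Cp2Zr(H)Cl (THF, rt) followed by iodine should give the (E)-iodoalkene 16 by syn addition and iodinolysis with retention.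

**Further compounds**

F1 | step 5 | 2-methoxy-6-(methoxymethoxy)benzaldehyde | COCOc1cccc(OC)c1C=O
F2 | step 5 | (E)-4-[2-methoxy-6-(methoxymethoxy)phenyl]but-3-en-2-one | CC(=O)/C=C/c1c(OC)cccc1OCOC
F3 | step 5 | (E)-1-[2-methoxy-6-(methoxymethoxy)phenyl]-3-methylbuta-1,3-diene | CC(=C)/C=C/c1c(OC)cccc1OCOC
F4 | step 11 | (1R,6R)-1-ethenyl-6-[2-methoxy-6-(methoxymethoxy)phenyl]-1,4-dimethylcyclohex-4-ene | C=C[C@@]1(C)CCC(C)=C[C@H]1c1c(OC)cccc1OCOC
F5 | step 7 | (1S,6R)-1-ethynyl-6-[2-methoxy-6-(methoxymethoxy)phenyl]-1,4-dimethylcyclohex-4-ene | C#C[C@@]1(C)CCC(C)=C[C@H]1c1c(OC)cccc1OCOC
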